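**Retrosynthetic overview**

1. Both C–Br bonds come last, from diol 18 by double SN2 bromination with inversion. The allylic carbinol comes from CBS reduction of Z-enone 16, and the ethyl group from EtLi addition to Z-acid 14.
2. The oxolane C2–H and the Z-acrylic acid of 14 come from reductive opening of spiro-butenolide 11.
3. 11 comes from furan diol 8 by singlet-oxygen dearomatisation: the furan C3=C4 bond becomes the Z-alkene and the side-chain hydroxyl closes the oxolane. This is the only ring that is kept; the butenolide ring formed with it is opened again in step 6.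
4. 8 comes from 2-acetylfuran and α-chloroaldehyde 4 by anti-aldol addition (Cl/O pair), then 1,3-anti reduction.
5. 4 comes from pent-4-enal by Z-selective enyne cross-metathesis and organocatalytic α-chlorination.

Assumption: silyl enyne 2 is taken as a purchasable building block (otherwise one Sonogashira step from vinyl bromide and triisopropylsilylacetylene).
Assumption: the (2S,5S) antipode of 2,5-diphenylpyrrolidine is the one that gives (R)-2-chloroaldehydes; if the sense is the reverse, its mirror image is used.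

**Route**

Step 1
Reactants: 1 pent-4-enal; 2 triisopropyl(but-3-en-1-yn-1-yl)silane
Product: 3 (4Z)-7-(triisopropylsilyl)hept-4-en-6-ynal
Conditions: second-generation Grubbs catalyst RuCl2(=CHPh)(H2IMes)(PCy3) (5 mol %), 1 (3 equiv), CH2Cl2, 40 °C; chromatography to remove the minor E isomer
Reagents that add atoms: none
Why: Olefin cross-metathesis of a terminal alkene with a silyl 1,3-enyne, which favours the Z-enyne (typically about 5:1 or better); no stereocentre is formed.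

Step 2
Reactants: 3 (4Z)-7-(triisopropylsilyl)hept-4-en-6-ynal
Product: 4 (2R,4Z)-2-chloro-7-(triisopropylsilyl)hept-4-en-6-ynal
Conditions: N-chlorosuccinimide (1.3 equiv), (2S,5S)-2,5-diphenylpyrrolidine (10 mol %), CH2Cl2, 0 °C to rt; pentane, filtration; used at once
Reagents that add atoms: N-chlorosuccinimide, O=C1CCC(=O)N1Cl
Why: Organocatalytic enamine α-chlorination (Jørgensen type) in which the C2-symmetric pyrrolidine shields one enamine face, so chlorine is delivered to set C2 as R; the product is used directly because α-chloroaldehydes racemise on storage.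

Step 3
Reactants: 5 2-acetylfuran; 4 (2R,4Z)-2-chloro-7-(triisopropylsilyl)hept-4-en-6-ynal
Product: 7 (3S,4R,6Z)-4-chloro-1-(furan-2-yl)-3-hydroxy-9-(triisopropylsilyl)non-6-en-8-yn-1-one, via lithium enolate 6 (not isolated)
Conditions: LiN(iPr)2 (1.05 equiv), THF, −78 °C; then 4, −78 °C, 20 min; AcOH/THF quench at −78 °C
Reagents that add atoms: none
Why: Lithium-enolate aldol addition to an α-chloroaldehyde under Cornforth (polar Felkin–Anh) control gives the 1,2-anti chlorohydrin, setting C3 as S relative to the C4 chloride, and the cold acidic quench prevents retro-aldol and epoxide formation.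

Step 4
Reactants: 7 (3S,4R,6Z)-4-chloro-1-(furan-2-yl)-3-hydroxy-9-(triisopropylsilyl)non-6-en-8-yn-1-one
Product: 8 (1S,3S,4R,6Z)-4-chloro-1-(furan-2-yl)-9-(triisopropylsilyl)non-6-en-8-yne-1,3-diol
Conditions: Me4NBH(OAc)3 (5 equiv), MeCN/AcOH 1:1, −30 to −10 °C
Reagents that add atoms: none
Why: Evans–Saksena directed reduction in which the acetoxyborohydride bound to the C3 hydroxyl delivers hydride internally through a chair transition state, giving the 1,3-anti diol and setting C1 as S.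

Step 5 (key step)
Reactants: 8 (1S,3S,4R,6Z)-4-chloro-1-(furan-2-yl)-9-(triisopropylsilyl)non-6-en-8-yne-1,3-diol
Product: 11 (7S,9S)-7-[(1R,3Z)-1-chloro-6-(triisopropylsilyl)hex-3-en-5-yn-1-yl]-9-hydroxy-1,6-dioxaspiro[4.4]non-3-en-2-one as a mixture of C5 spiro epimers, via furan endoperoxide 9 (not isolated), via γ-hydroxybutenolide 10 (not isolated)
Conditions: O2, 5,10,15,20-tetraphenylporphyrin (1 mol %), visible light, iPr2NEt (0.3 equiv), CH2Cl2, −78 °C; then 10-camphorsulfonic acid (0.5 equiv), 4 Å sieves, 0 °C to rt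
Reagents that add atoms: dioxygen, O=O
Why: Singlet-oxygen [4+2] dearomatisation of the furan, base-induced Kornblum–DeLaMare fragmentation of endoperoxide 9 to γ-hydroxybutenolide 10, then acid-catalysed spiroketalisation by the C3 hydroxyl (the C1 hydroxyl would have to close a three-membered ring); the furan C3=C4 bond survives as a ring-locked cis alkene and the spiro centre is erased in step 6.

Step 6
Reactants: 11 (7S,9S)-7-[(1R,3Z)-1-chloro-6-(triisopropylsilyl)hex-3-en-5-yn-1-yl]-9-hydroxy-1,6-dioxaspiro[4.4]non-3-en-2-one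
Product: 14 (2Z)-3-[(2R,3S,5S)-5-[(1R,3Z)-1-chloro-6-(triisopropylsilyl)hex-3-en-5-yn-1-yl]-3-hydroxyoxolan-2-yl]prop-2-enoic acid, via oxocarbenium carboxylate 12 (not isolated), via triethylsilyl ester 13 (not isolated)
Conditions: Et3SiH (5 equiv), BF3·OEt2 (3 equiv), CH2Cl2, −78 to −30 °C; aq. NaHCO3, then pH 3
Reagents that add atoms: none
Why: Proposed new method: BF3 activates the lactone carbonyl so the spiro C–O(acyl) bond ionises (carboxylate is the better leaving group and the remaining ring oxygen stabilises the cation) to oxocarbenium 12, which Et3SiH reduces from the face cis to the neighbouring C3 oxygen (inside attack on the envelope with that C–O bond pseudo-equatorial, Woerpel model), setting oxolane C2 as R (2,3-trans and 2,5-trans) and releasing the Z-acid; the closest known reactions are Et3SiH/Lewis acid reductions of anomeric esters and ketose lactols (Kishi-type), including Achmatowicz hemiketals that carry the same enone.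

Step 7
Reactants: 14 (2Z)-3-[(2R,3S,5S)-5-[(1R,3Z)-1-chloro-6-(triisopropylsilyl)hex-3-en-5-yn-1-yl]-3-hydroxyoxolan-2-yl]prop-2-enoic acid
Product: 16 (1Z)-1-[(2R,3S,5S)-5-[(1R,3Z)-1-chloro-6-(triisopropylsilyl)hex-3-en-5-yn-1-yl]-3-hydroxyoxolan-2-yl]pent-1-en-3-one, via trilithium gem-diolate 15 (not isolated)
Conditions: EtLi (3.5 equiv), Et2O, −78 to −20 °C; inverse quench into cold aq. NH4Cl
Reagents that add atoms: ethyllithium, [Li]CC
Why: Classical ketone synthesis from a carboxylic acid and an organolithium, in which gem-diolate 15 is stable until the quench, so only one ethyl group adds and the Z-alkene is kept; no stereocentre is formed.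

Step 8
Reactants: 16 (1Z)-1-[(2R,3S,5S)-5-[(1R,3Z)-1-chloro-6-(triisopropylsilyl)hex-3-en-5-yn-1-yl]-3-hydroxyoxolan-2-yl]pent-1-en-3-one
Product: 17 (2R,3S,5S)-5-[(1R,3Z)-1-chloro-6-(triisopropylsilyl)hex-3-en-5-yn-1-yl]-2-[(1Z,3S)-3-hydroxypent-1-en-1-yl]oxolan-3-ol
Conditions: (R)-1-methyl-3,3-diphenyltetrahydro-1H,3H-pyrrolo[1,2-c][1,3,2]oxazaborole ((R)-Me-CBS, 0.5 equiv), catecholborane (3 equiv), toluene, −78 °C
Reagents that add atoms: none
Why: Corey–Bakshi–Shibata reduction in which the Z-alkenyl group acts as the large substituent, so the (R)-catalyst gives the (S)-allylic alcohol; catecholborane at −78 °C avoids hydroboration and Z/E isomerisation.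

Step 9
Reactants: 17 (2R,3S,5S)-5-[(1R,3Z)-1-chloro-6-(triisopropylsilyl)hex-3-en-5-yn-1-yl]-2-[(1Z,3S)-3-hydroxypent-1-en-1-yl]oxolan-3-ol
Product: 18 (2R,3S,5S)-5-[(1R,3Z)-1-chlorohex-3-en-5-yn-1-yl]-2-[(1Z,3S)-3-hydroxypent-1-en-1-yl]oxolan-3-ol
Conditions: Bu4NF (1.2 equiv), THF, 0 °C to rt
Reagents that add atoms: none
Why: Fluoride-induced protodesilylation of the alkynylsilane leaves all stereocentres untouched, and is placed before halogenation because the allylic bromide would not survive fluoride.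

Step 10
Reactants: 18 (2R,3S,5S)-5-[(1R,3Z)-1-chlorohex-3-en-5-yn-1-yl]-2-[(1Z,3S)-3-hydroxypent-1-en-1-yl]oxolan-3-ol
Product: 19 (2R,3R,5S)-3-bromo-2-[(1Z,3R)-3-bromopent-1-en-1-yl]-5-[(1R,3Z)-1-chlorohex-3-en-5-yn-1-yl]oxolane
Conditions: CBr4 (6 equiv), P(n-C8H17)3 (6 equiv), toluene, 0 °C, then 60 °C
Reagents that add atoms: carbon tetrabromide, BrC(Br)(Br)Br
Why: Double Appel-type bromination (Murai conditions) in which each alkoxyphosphonium ion is displaced by bromide in an SN2 reaction with inversion, turning the ring C3 (S) and side-chain C3 (S) carbinols into the two (R)-bromides of the target.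

**Compound list**

1 | pent-4-enal | C=CCCC=O | starting material
2 | triisopropyl(but-3-en-1-yn-1-yl)silane | C=CC#C[Si](C(C)C)(C(C)C)C(C)C | starting material
3 | (4Z)-7-(triisopropylsilyl)hept-4-en-6-ynal | CC(C)[Si](C(C)C)(C(C)C)C#C/C=C\CCC=O | intermediate
4 | (2R,4Z)-2-chloro-7-(triisopropylsilyl)hept-4-en-6-ynal | CC(C)[Si](C(C)C)(C(C)C)C#C/C=C\C[C@@H](Cl)C=O | intermediate
5 | 2-acetylfuran | CC(=O)c1ccco1 | starting material
6 | lithium enolate of 2-acetylfuran (not isolated) | C=C(O[Li])c1ccco1 | intermediate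
7 | (3S,4R,6Z)-4-chloro-1-(furan-2-yl)-3-hydroxy-9-(triisopropylsilyl)non-6-en-8-yn-1-one | CC(C)[Si](C(C)C)(C(C)C)C#C/C=C\C[C@@H](Cl)[C@@H](O)CC(=O)c1ccco1 | intermediate
8 | (1S,3S,4R,6Z)-4-chloro-1-(furan-2-yl)-9-(triisopropylsilyl)non-6-en-8-yne-1,3-diol | CC(C)[Si](C(C)C)(C(C)C)C#C/C=C\C[C@@H](Cl)[C@@H](O)C[C@H](O)c1ccco1 | intermediate
9 | furan endoperoxide of 8 (2,3,7-trioxabicyclo[2.2.1]hept-5-ene, bridgehead configuration not defined; not isolated) | CC(C)[Si](C(C)C)(C(C)C)C#C/C=C\C[C@@H](Cl)[C@@H](O)C[C@H](O)C12OOC(C=C1)O2 | intermediate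
10 | γ-hydroxybutenolide: 5-hydroxy-5-[(1S,3S,4R,6Z)-4-chloro-1,3-dihydroxy-9-(triisopropylsilyl)non-6-en-8-yn-1-yl]furan-2(5H)-one (C5 not defined; not isolated) | CC(C)[Si](C(C)C)(C(C)C)C#C/C=C\C[C@@H](Cl)[C@@H](O)C[C@H](O)C1(O)OC(=O)C=C1 | intermediate
11 | (7S,9S)-7-[(1R,3Z)-1-chloro-6-(triisopropylsilyl)hex-3-en-5-yn-1-yl]-9-hydroxy-1,6-dioxaspiro[4.4]non-3-en-2-one (C5 spiro epimers) | CC(C)[Si](C(C)C)(C(C)C)C#C/C=C\C[C@@H](Cl)[C@@H]1C[C@H](O)C2(C=CC(=O)O2)O1 | intermediate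
12 | ring oxocarbenium carboxylate zwitterion from 11 (not isolated) | CC(C)[Si](C(C)C)(C(C)C)C#C/C=C\C[C@@H](Cl)[C@@H]1C[C@H](O)C(/C=C\C([O-])=O)=[O+]1 | intermediate
13 | triethylsilyl ester of 14 (not isolated) | CC(C)[Si](C(C)C)(C(C)C)C#C/C=C\C[C@@H](Cl)[C@@H]1C[C@H](O)[C@@H](/C=C\C(=O)O[Si](CC)(CC)CC)O1 | intermediate
14 | (2Z)-3-[(2R,3S,5S)-5-[(1R,3Z)-1-chloro-6-(triisopropylsilyl)hex-3-en-5-yn-1-yl]-3-hydroxyoxolan-2-yl]prop-2-enoic acid | CC(C)[Si](C(C)C)(C(C)C)C#C/C=C\C[C@@H](Cl)[C@@H]1C[C@H](O)[C@@H](/C=C\C(O)=O)O1 | intermediate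
15 | trilithium gem-diolate from 14 and EtLi (not isolated) | CC(C)[Si](C(C)C)(C(C)C)C#C/C=C\C[C@@H](Cl)[C@@H]1C[C@H](O[Li])[C@@H](/C=C\C(CC)(O[Li])O[Li])O1 | intermediate
16 | (1Z)-1-[(2R,3S,5S)-5-[(1R,3Z)-1-chloro-6-(triisopropylsilyl)hex-3-en-5-yn-1-yl]-3-hydroxyoxolan-2-yl]pent-1-en-3-one | CC(C)[Si](C(C)C)(C(C)C)C#C/C=C\C[C@@H](Cl)[C@@H]1C[C@H](O)[C@@H](/C=C\C(=O)CC)O1 | intermediate
17 | (2R,3S,5S)-5-[(1R,3Z)-1-chloro-6-(triisopropylsilyl)hex-3-en-5-yn-1-yl]-2-[(1Z,3S)-3-hydroxypent-1-en-1-yl]oxolan-3-ol | CC(C)[Si](C(C)C)(C(C)C)C#C/C=C\C[C@@H](Cl)[C@@H]1C[C@H](O)[C@@H](/C=C\[C@@H](O)CC)O1 | intermediate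
18 | (2R,3S,5S)-5-[(1R,3Z)-1-chlorohex-3-en-5-yn-1-yl]-2-[(1Z,3S)-3-hydroxypent-1-en-1-yl]oxolan-3-ol | C#C/C=C\C[C@@H](Cl)[C@@H]1C[C@H](O)[C@@H](/C=C\[C@@H](O)CC)O1 | intermediate
19 | (2R,3R,5S)-3-bromo-2-[(1Z,3R)-3-bromopent-1-en-1-yl]-5-[(1R,3Z)-1-chlorohex-3-en-5-yn-1-yl]oxolane | C#C/C=C\C[C@@H](Cl)[C@@H]1C[C@@H](Br)[C@@H](/C=C\[C@H](Br)CC)O1 | target

**Step count**

Total steps: 10. Longest linear sequence: 10 (from 1 to 19).

**Three steps most likely to fail, with fallbacks**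

Step 6. The reductive opening of the spirolactone is unprecedented in this exact form. The facial selectivity rests on a free hydroxyl next to the cation, and the Z-acid could isomerise under the Lewis acid. The fallback makes the hydride delivery intramolecular. It sets out from 11, which is silylated with chlorodiisopropylsilane and imidazole in CH2Cl2 to give (7S,9S)-7-[(1R,3Z)-1-chloro-6-(triisopropylsilyl)hex-3-en-5-yn-1-yl]-9-[(diisopropylsilyl)oxy]-1,6-dioxaspiro[4.4]non-3-en-2-one F1. Catalytic TMSOTf at −78 °C ionises the spiro centre, the tethered Si–H transfers hydride on the face of its own oxygen, and the silicon is caught by the carboxylate as the eight-membered cyclic diisopropylsilylene ester F2. Mild aqueous acid hydrolyses this, and the fallback comes back to the route at 14.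

Step 7. EtLi may deprotonate at the γ-position, attack the enyne or the chloride, or erode the Z geometry. The fallback replaces direct addition by an acyl-transfer sequence. It sets out from 14, which is coupled with N,O-dimethylhydroxylamine hydrochloride (EDC·HCl, HOBt, iPr2NEt, CH2Cl2) to give (2Z)-3-[(2R,3S,5S)-5-[(1R,3Z)-1-chloro-6-(triisopropylsilyl)hex-3-en-5-yn-1-yl]-3-hydroxyoxolan-2-yl]-N-methoxy-N-methylprop-2-enamide F3. EtMgBr (3 equiv, THF, −40 °C, acidic quench) then gives the ketone, and the fallback comes back to the route at 16.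

Step 10. The hindered ring alcohol needs heat, and the allylic bromide formed first may epimerise or undergo 1,3-shift under those conditions. The fallback installs the two bromides separately and changes the activation. It sets out from 16, which is converted with Tf2O and 2,6-lutidine at −78 °C into (2R,3S,5S)-5-[(1R,3Z)-1-chloro-6-(triisopropylsilyl)hex-3-en-5-yn-1-yl]-2-[(1Z)-3-oxopent-1-en-1-yl]oxolan-3-yl trifluoromethanesulfonate F4. Bu4NBr at −78 to 0 °C displaces this with inversion to give (1Z)-1-[(2R,3R,5S)-3-bromo-5-[(1R,3Z)-1-chloro-6-(triisopropylsilyl)hex-3-en-5-yn-1-yl]oxolan-2-yl]pent-1-en-3-one F5. CBS reduction as in step 8 gives (1Z,3S)-1-[(2R,3R,5S)-3-bromo-5-[(1R,3Z)-1-chloro-6-(triisopropylsilyl)hex-3-en-5-yn-1-yl]oxolan-2-yl]pent-1-en-3-ol F6. Bu4NF buffered with AcOH at 0 °C gives (1Z,3S)-1-[(2R,3R,5S)-3-bromo-5-[(1R,3Z)-1-chlorohex-3-en-5-yn-1-yl]oxolan-2-yl]pent-1-en-3-ol F7. A cold Appel reaction (CBr4, PPh3, CH2Cl2, 0 °C) on the allylic alcohol alone then brings the fallback back to the route at 19.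

**Further compounds**

F1 | step 6 | (7S,9S)-7-[(1R,3Z)-1-chloro-6-(triisopropylsilyl)hex-3-en-5-yn-1-yl]-9-[(diisopropylsilyl)oxy]-1,6-dioxaspiro[4.4]non-3-en-2-one | CC(C)[Si](C(C)C)(C(C)C)C#C/C=C\C[C@@H](Cl)[C@@H]1C[C@H](O[SiH](C(C)C)C(C)C)C2(C=CC(=O)O2)O1
F2 | step 6 | eight-membered cyclic diisopropylsilylene ester linking the oxolane C3 oxygen and the carboxylate of 14 | CC(C)[Si](C(C)C)(C(C)C)C#C/C=C\C[C@@H](Cl)[C@@H]1C[C@@H]2O[Si](C(C)C)(C(C)C)OC(=O)/C=C\[C@H]2O1
F3 | step 7 | (2Z)-3-[(2R,3S,5S)-5-[(1R,3Z)-1-chloro-6-(triisopropylsilyl)hex-3-en-5-yn-1-yl]-3-hydroxyoxolan-2-yl]-N-methoxy-N-methylprop-2-enamide | CC(C)[Si](C(C)C)(C(C)C)C#C/C=C\C[C@@H](Cl)[C@@H]1C[C@H](O)[C@@H](/C=C\C(=O)N(C)OC)O1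
F4 | step 10 | (2R,3S,5S)-5-[(1R,3Z)-1-chloro-6-(triisopropylsilyl)hex-3-en-5-yn-1-yl]-2-[(1Z)-3-oxopent-1-en-1-yl]oxolan-3-yl trifluoromethanesulfonate | CC(C)[Si](C(C)C)(C(C)C)C#C/C=C\C[C@@H](Cl)[C@@H]1C[C@H](OS(=O)(=O)C(F)(F)F)[C@@H](/C=C\C(=O)CC)O1
F5 | step 10 | (1Z)-1-[(2R,3R,5S)-3-bromo-5-[(1R,3Z)-1-chloro-6-(triisopropylsilyl)hex-3-en-5-yn-1-yl]oxolan-2-yl]pent-1-en-3-one | CC(C)[Si](C(C)C)(C(C)C)C#C/C=C\C[C@@H](Cl)[C@@H]1C[C@@H](Br)[C@@H](/C=C\C(=O)CC)O1
F6 | step 10 | (1Z,3S)-1-[(2R,3R,5S)-3-bromo-5-[(1R,3Z)-1-chloro-6-(triisopropylsilyl)hex-3-en-5-yn-1-yl]oxolan-2-yl]pent-1-en-3-ol | CC(C)[Si](C(C)C)(C(C)C)C#C/C=C\C[C@@H](Cl)[C@@H]1C[C@@H](Br)[C@@H](/C=C\[C@@H](O)CC)O1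
F7 | step 10 | (1Z,3S)-1-[(2R,3R,5S)-3-bromo-5-[(1R,3Z)-1-chlorohex-3-en-5-yn-1-yl]oxolan-2-yl]pent-1-en-3-ol | C#C/C=C\C[C@@H](Cl)[C@@H]1C[C@@H](Br)[C@@H](/C=C\[C@@H](O)CC)O1
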